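A minute is my yardstick: what does one target molecule do in it?

| flask | substrate | reagent | free catalyst | second catalyst | remark | time |
|---|---|---|---|---|---|---|
| ash | 10 mM | 18 mM | 20 µM | 50 µM | run made earlier |  |
| birch | 10 mM | 29 mM | 20 µM | 50 µM | run made earlier |  |
| oak | 10 mM | 13 mM | 30 µM | 50 µM | run made earlier |  |
| flask | 10 mM | 13.0 mM | 20 µM | 50 µM |  | 30 min |

- ash (time / min: target / %, isomer of the product / %): 4.00: 8, 1; 8.00: 7, 5; 10.0: 8, 6; 15.0: 8, 9; 20.0: 10, 10
- birch (time / min: target / %, isomer of the product / %): 1.33: 10, 0; 2.50: 7, 0; 5.00: 10, 5; 10.0: 11, 8; 20.0: 19, 13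
- oak (time / min: target / %, isomer of the product / %): 1.50: 4, 3; 5.00: 5, 4; 8.00: 4, 5; 12.0: 6, 3; 20.0: 8, 8

(each reading ± 1.5 percentage points)



- ratio of target to isomer of the product at 1.0 min
- ratio of target to isomer of the product at 30 min

At 20.0 min, ash reads 10 % target and 10 % isomer of the product, and oak reads 8 % and 8 %, so I let a molecule cross equally often either way. In ash, the gap [target] − [isomer of the product] falls from 7 percentage points at 4.00 min to 2 points at 8.00 min. This gives the memory time τ, the time for the gap to shrink e-fold (a relaxation time), read with the scatter of the readings: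

τ = 3.19 min, crossing rate each way 0.157 /min

The second time is the age A of the product pool. Early in the flask, I take target as made steadily, so its mean age at 1.0 min is shorter than τ:

A = 0.500 min, crossed share 0.0783, ratio 11.8

Late, I use the fill time F, the pool over its pace of filling, in place of the age. I borrow the pace of oak, which has the same reagent charge but more free catalyst. New target widens the gap, and memory closes it, so the gap rests at pace × τ:

pace 0.00486 /min of the charge, pool 20.9 %, F = 42.9 min

ratio = (F + τ)/(F − τ) = 1.16

The forecast gives 5 and 0.9, calling the early ratio “very uncertain because the denominator is tiny”, and my early figure is higher. The flask gives 11.4 and 1.15.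

    target ⇌ isomer of the product (K = 0.980, k = 0.00320 /s)
    substrate + free catalyst ⇌ free catalyst + open intermediate (K = 0.550, k = 730 /M/s)
    second catalyst + open intermediate ⇌ catalyst intermediate (K = 47.0 /M, k = 3500 /M/s)
    reagent + catalyst intermediate → second catalyst + target (k = 170 /M/s)
    reagent ⇌ dormant form (K = 13.0, k = 0.0190 /s)

The neighbour charged with 52 mM of reagent keeps τ and the early age in my reckoning, so I get 11.8 for it again, and it gives 11.3. At 30.0 min it holds 31.5 % target and 28.1 % isomer of the product, a ratio of 1.12.

The readings are simulated with made-up constants, noise included.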